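The readings stem from a simulated flask from invented constants; noise was put on by code.

I asked which flask, epsilon or beta, ended with the higher share of L in all that became L or Z, and whether the two lay more than 2 percentage points apart.

| setting | north-east | west | epsilon | beta |
|---|---|---|---|---|
| Q | 0.12 M | 0.32 M | 0.15 M | 0.50 M |
| E | 31 mM (held) | 31 mM (held) | 31 mM (held) | 31 mM (held) |
| remark | run made earlier | run made earlier |  |  |
| time |  |  | 1.5 h | 5.0 h |

- north-east (time / h: L / %, Z / %): 0.167: 4.3, 0; 0.500: 11.8, 4.7; 0.833: 14.0, 10.9; 1.33: 14.3, 26.0; 2.00: 12.3, 44.4; 2.50: 7.0, 57.9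
- west (time / h: L / %, Z / %): 0.200: 1.9, 0; 0.333: 6.1, 0; 0.500: 6.4, 2.3; 0.833: 10.3, 2.0; 1.50: 13.0, 7.7; 2.50: 15.0, 18.1

(scatter of a reading: 1 percentage point)

- the flask that ends with the higher share of L in all that became L or Z, or "neither" when 2 percentage points or less lies between them (epsilon / beta / neither)
- share of L in all that became L or Z, epsilon
- share of L in all that became L or Z, beta

- at the start none of E is in solution

At the start of the earlier runs no E was in solution, and the first readings showed L without Z: 4.3% at 0.167 h in north-east and 1.9% at 0.200 h in west. In the middle of north-east, L read 14.3% at 1.33 h while Z climbed. By 2.50 h, north-east read 7.0% of L and 57.9% of Z, whereas west at 2.50 h read 15.0% and 18.1%. Since L holds one E and Z holds two, I reckoned the mean growth of L + 2Z from the last readings of each run: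

r = (L + 2Z) × [Q] charged / t

This gave 0.0589 M h⁻¹ in north-east and 0.0655 M h⁻¹ in west. The charge rose 2.67-fold but this rate 1.11-fold, so in these readings the growth of L + 2Z was nearly zero-order in Q, though faster in west, a thin gap given the scatter of 1 point.

What I carried forward was the load on the charge, the L + 2Z reached per Q charged, using the rate of the nearer run:

u = r × t / [Q] charged

Epsilon: 58.9%. Beta: 65.5%.

The readings placed the share of L at 45.3% for a load of 51.2% (west, 2.50 h) and at 35.5% for 66.3% (north-east, 1.33 h). Between these two readings I interpolated 40.3% for epsilon and 36.0% for beta, so my reckoning put epsilon ahead by 4.3 points, above the margin.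

The forecast differed, giving neither, with 38% for epsilon and 37% for beta: “Selectivity therefore depends only on conversion, not on Q concentration.”

The flask gave epsilon, with 37.3% against 32.3% for beta.

    Q + D → L + J (k = 84.0 L mol⁻¹ h⁻¹)
    Q + D → G + J (k = 40.0 L mol⁻¹ h⁻¹)
    D + L → Z + J (k = 340 L mol⁻¹ h⁻¹)
    D + G → Z + J (k = 48.0 L mol⁻¹ h⁻¹)
    E ⇌ D, rate k5*(csat - [D]) (kL = 2.80 h⁻¹)
    Q → X (k = 7.50 × 10⁻⁴ h⁻¹)

At the asked times L + 2Z stood at 59.3% of the charge in epsilon and 67.8% in beta, beside my loads of 58.9% and 65.5%. Carried to a reading of epsilon at 25 min, the load comes to 16.4%, L + 2Z in that flask stood at 13.8%, and the share of L stood at 77.2%.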